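**Retrosynthetic overview**

- Ring C is the only ring that is built. Its O1–C2 bond is closed second to last by a catalyst-controlled 6-endo oxa-Michael addition of a 2'-hydroxychalcone, and the four acetal ethers are then removed. Rings A and B come from phloroglucinol and 2,4-dihydroxybenzaldehyde.
- The chalcone is cut at C8a–O1 and C4a–C4 together. These two bonds stand on neighbouring carbons of ring A, between the C8 alkyl group and the C5 oxygen, so a C4a≡C8a aryne can insert into the C–O bond of a cinnamic acid and take up both at once, leaving the only free hydroxyl at C8a.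
- The aryne precursor is cut at the C8–CH2 bond: Negishi coupling of a chiral primary alkylzinc with an iodo(silyl)aryl triflate, itself made from phloroglucinol by two carbamate-directed ortho-metalations.
- The side-chain centre is set by auxiliary-controlled deconjugative α-alkylation of a 3-methylbut-2-enoyl imide. The acid partner comes from a Knoevenagel–Doebner condensation.

Key step: step 15

Assumption: the sense of induction of the cinchona thiourea on this unactivated chalcone is not fixed by analogy. The pseudoenantiomer that delivers the required C2 configuration is found in a first screen on a model chalcone without the side chain, and step 16 is written for it.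

**Route**

Step 1
Reactants: 1 phloroglucinol
Product: 2 3,5-bis(methoxymethoxy)phenol
Conditions: MOMCl (2.0 equiv), i-Pr2NEt, DMF, 0 °C → rt; chromatography
Reagents that add atoms: chloromethyl methyl ether COCCl
Why: Williamson-type O-alkylation of the phenoxide by the α-chloro ether; the three hydroxyls are equivalent, so the bis-ether is taken from the statistical mixture and the mono-ether can be resubmitted.

Step 2
Reactants: 2 3,5-bis(methoxymethoxy)phenol
Product: 3 3,5-bis(methoxymethoxy)phenyl N,N-diethylcarbamate
Conditions: NaH, THF, 0 °C; ClC(O)NEt2, rt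
Reagents that add atoms: N,N-diethylcarbamoyl chloride CCN(CC)C(Cl)=O
Why: Acyl substitution at the carbamoyl chloride by the sodium phenoxide marks the one oxygen that will become the triflate and puts the strongest oxygen directing group on it.

Step 3
Reactants: 3 3,5-bis(methoxymethoxy)phenyl N,N-diethylcarbamate
Product: 5 3,5-bis(methoxymethoxy)-2-(trimethylsilyl)phenyl N,N-diethylcarbamate, via aryllithium 4 (not isolated)
Conditions: s-BuLi, TMEDA, THF, −78 °C; Me3SiCl, −78 °C → rt
Reagents that add atoms: chlorotrimethylsilane C[Si](C)(C)Cl; sec-butyllithium CCC(C)[Li] (lithium only in intermediate 4)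
Why: Directed ortho-metalation: the carbamate outranks the acetal ethers as director, so the hydrogen between the carbamate and a methoxymethoxy group should be removed (the two such positions are equivalent), the anionic ortho-Fries shift is frozen at −78 °C, and the aryllithium is silylated.

Step 4
Reactants: 5 3,5-bis(methoxymethoxy)-2-(trimethylsilyl)phenyl N,N-diethylcarbamate
Product: 7 2-iodo-3,5-bis(methoxymethoxy)-6-(trimethylsilyl)phenyl N,N-diethylcarbamate, via aryllithium 6 (not isolated)
Conditions: s-BuLi, TMEDA, THF, −78 °C; I2, THF, −78 → 0 °C; aq Na2S2O3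
Reagents that add atoms: iodine II; sec-butyllithium CCC(C)[Li] (lithium only in intermediate 6)
Why: A second directed ortho-metalation should take the remaining hydrogen between the carbamate and an acetal ether in preference to the one between two acetal ethers, and iodine traps the aryllithium.

Step 5
Reactants: 7 2-iodo-3,5-bis(methoxymethoxy)-6-(trimethylsilyl)phenyl N,N-diethylcarbamate
Product: 8 2-iodo-3,5-bis(methoxymethoxy)-6-(trimethylsilyl)phenol
Conditions: Cp2Zr(H)Cl (3 equiv), THF, rt; aq NH4Cl
Reagents that add atoms: none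
Why: Reductive cleavage of an aryl O-carbamate by zirconocene chloride hydride (hydrozirconation of the C=O, then loss of the aryloxide), chosen because it needs no bulky nucleophile at the doubly flanked carbamate and leaves the aryl iodide, the aryl silane and the acetal ethers alone; no alkene is present yet.

Step 6
Reactants: 8 2-iodo-3,5-bis(methoxymethoxy)-6-(trimethylsilyl)phenol
Product: 9 2-iodo-3,5-bis(methoxymethoxy)-6-(trimethylsilyl)phenyl trifluoromethanesulfonate
Conditions: Tf2O, pyridine, CH2Cl2, −20 → 0 °C
Reagents that add atoms: trifluoromethanesulfonic anhydride O=S(=O)(OS(=O)(=O)C(F)(F)F)C(F)(F)F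
Why: O-Sulfonylation of the hindered phenol by the small, highly electrophilic anhydride gives the ortho-silyl aryl triflate; pyridine buffers the acid so the acetal ethers survive.

Step 7
Reactants: 10 3-methylbut-2-enoic acid; 11 (4S)-4-benzyl-1,3-oxazolidin-2-one
Product: 13 (4S)-4-benzyl-3-(3-methylbut-2-enoyl)-1,3-oxazolidin-2-one, via mixed anhydride 12 (not isolated)
Conditions: t-BuCOCl, Et3N, THF, −20 °C; then 11, LiCl, rt
Reagents that add atoms: pivaloyl chloride CC(C)(C)C(Cl)=O (its atoms stay only in intermediate 12)
Why: N-Acylation of the oxazolidinone through the mixed pivalic anhydride, which is attacked at its less hindered carbonyl under LiCl/Et3N activation.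

Step 8
Reactants: 14 3-methylbut-3-en-1-ol
Product: 15 3-methylbut-3-en-1-yl trifluoromethanesulfonate
Conditions: Tf2O, 2,6-lutidine, CH2Cl2, −78 °C; cold pentane filtration through silica, used at once
Reagents that add atoms: trifluoromethanesulfonic anhydride O=S(=O)(OS(=O)(=O)C(F)(F)F)C(F)(F)F
Why: O-Triflation of the primary alcohol at low temperature with a hindered base turns the unactivated homoallylic carbon into an electrophile that reacts with an imide enolate at −78 °C, where the corresponding iodide would mainly eliminate.

Step 9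
Reactants: 13 (4S)-4-benzyl-3-(3-methylbut-2-enoyl)-1,3-oxazolidin-2-one; 15 3-methylbut-3-en-1-yl trifluoromethanesulfonate
Product: 17 (4S)-4-benzyl-3-[(2S)-5-methyl-2-(prop-1-en-2-yl)hex-5-enoyl]-1,3-oxazolidin-2-one, via sodium dienolate 16 (not isolated)
Conditions: NaN(SiMe3)2, THF, −78 °C; then 15, −78 → −40 °C
Reagents that add atoms: sodium bis(trimethylsilyl)amide C[Si](C)(C)[N-][Si](C)(C)C.[Na+] (sodium only in intermediate 16)
Why: Deconjugative α-alkylation of an N-enoyl oxazolidinone: γ-deprotonation gives the chelated (Z)-sodium dienolate, which is alkylated at Cα on the face away from the benzyl group, so the new centre should be (S) and the double bond moves out of conjugation to leave the isopropenyl group.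

Step 10
Reactants: 17 (4S)-4-benzyl-3-[(2S)-5-methyl-2-(prop-1-en-2-yl)hex-5-enoyl]-1,3-oxazolidin-2-one
Product: 18 (2S)-5-methyl-2-(prop-1-en-2-yl)hex-5-en-1-ol
Conditions: LiBH4, MeOH (1 equiv), Et2O, 0 °C
Reagents that add atoms: none
Why: Hydride reduction of the exocyclic imide carbonyl (reductive auxiliary cleavage) at 0 °C is mild enough not to epimerise or conjugate the α-centre, and the auxiliary is recovered.

Step 11
Reactants: 18 (2S)-5-methyl-2-(prop-1-en-2-yl)hex-5-en-1-ol
Product: 19 (2S)-1-iodo-5-methyl-2-(prop-1-en-2-yl)hex-5-ene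
Conditions: I2, PPh3, imidazole, CH2Cl2, 0 °C → rt
Reagents that add atoms: iodine II
Why: Appel-type iodination: the alkoxyphosphonium ion is displaced by iodide at the primary carbon, so the adjacent stereocentre is untouched.

Step 12
Reactants: 19 (2S)-1-iodo-5-methyl-2-(prop-1-en-2-yl)hex-5-ene; 9 2-iodo-3,5-bis(methoxymethoxy)-6-(trimethylsilyl)phenyl trifluoromethanesulfonate
Product: 21 3,5-bis(methoxymethoxy)-2-[(2R)-5-methyl-2-(prop-1-en-2-yl)hex-5-en-1-yl]-6-(trimethylsilyl)phenyl trifluoromethanesulfonate, via alkylzinc iodide 20 (not isolated)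
Conditions: Zn dust (activated with BrCH2CH2Br, Me3SiCl), LiCl, THF, 40 °C; solution decanted from Zn; 9, Pd(OAc)2 (3 mol %), SPhos (6 mol %), THF, 45 °C
Reagents that add atoms: zinc [Zn] (zinc only in intermediate 20)
Why: Negishi sp3–sp2 coupling: zerovalent palladium inserts into the C–I bond far faster than into the triflate flanked by iodine and silicon, the primary alkylzinc with its β-stereocentre transmetalates and the bulky biaryl phosphine enforces reductive elimination before β-hydride elimination, so the centre is retained (the descriptor changes from S to R only by priority); without fluoride the silyl triflate is inert, and the zinc reagent is decanted from excess metal so that no arylzinc forms next to the triflate.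

Step 13
Reactants: 22 2,4-dihydroxybenzaldehyde
Product: 23 2,4-bis(methoxymethoxy)benzaldehyde
Conditions: MOMCl (2.5 equiv), K2CO3, acetone, reflux
Reagents that add atoms: chloromethyl methyl ether COCCl
Why: Williamson-type O-alkylation of both phenols; the chelated 2-hydroxyl needs the excess reagent and heat.

Step 14
Reactants: 23 2,4-bis(methoxymethoxy)benzaldehyde; 24 malonic acid
Product: 26 (2E)-3-[2,4-bis(methoxymethoxy)phenyl]prop-2-enoic acid, via arylidenemalonic acid 25 (not isolated)
Conditions: pyridine, piperidine (cat.), 90 °C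
Reagents that add atoms: none
Why: Knoevenagel–Doebner condensation: the arylidenemalonic acid loses CO2 in hot pyridine to give the (E)-cinnamic acid, and the basic medium spares the acetal ethers.

Step 15
Reactants: 21 3,5-bis(methoxymethoxy)-2-[(2R)-5-methyl-2-(prop-1-en-2-yl)hex-5-en-1-yl]-6-(trimethylsilyl)phenyl trifluoromethanesulfonate; 26 (2E)-3-[2,4-bis(methoxymethoxy)phenyl]prop-2-enoic acid
Product: 28 (2E)-3-[2,4-bis(methoxymethoxy)phenyl]-1-{2-hydroxy-4,6-bis(methoxymethoxy)-3-[(2R)-5-methyl-2-(prop-1-en-2-yl)hex-5-en-1-yl]phenyl}prop-2-en-1-one, via aryne 27 (not isolated)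
Conditions: 26 (1.5 equiv), CsF (4 equiv), THF, sealed tube, 125 °C; cold pH 7 phosphate buffer quench
Reagents that add atoms: none
Why: Fluoride attack on silicon expels triflate and releases the C4a≡C8a aryne; the cesium carboxylate of 26 adds through oxygen to C8a, the aryl carbanion left at C4a closes onto the ester carbonyl, and the four-membered alkoxide opens to the C8a phenoxide and the C4a aryl ketone, so O1 and the C4 acyl carbon arrive on neighbouring carbons in one operation. The closest known reaction type is the fluoride-induced insertion of arynes into the C–O bond of carboxylic acids, α,β-unsaturated acids included, which gives ortho-hydroxyaryl ketones. No ring is closed and no stereocentre is formed; the side-chain centre is not touched. The step needs oxygen attack at C8a and not at C4a, which the C5 methoxymethoxy group secures by distorting the triple bond inductively and by stabilising the carbanion that develops next to it at C4a, outweighing the small steric bias of the C8 alkyl group. It also needs acyl transfer to outrun protonation of the aryl carbanion (aprotic THF, sparingly soluble CsF, heat) and bimolecular capture to outrun an ene reaction with the side-chain alkenes (excess carboxylate; the nearest isopropenyl group is tied through its central carbon by only two atoms and cannot bring an allylic hydrogen over C4a). The hindered, chelated phenoxide is held as its cesium salt until the cold buffered quench, so that it should not close onto the electron-rich enone in the flask.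

Step 16
Reactants: 28 (2E)-3-[2,4-bis(methoxymethoxy)phenyl]-1-{2-hydroxy-4,6-bis(methoxymethoxy)-3-[(2R)-5-methyl-2-(prop-1-en-2-yl)hex-5-en-1-yl]phenyl}prop-2-en-1-one
Product: 29 (2S)-2-[2,4-bis(methoxymethoxy)phenyl]-5,7-bis(methoxymethoxy)-8-[(2R)-5-methyl-2-(prop-1-en-2-yl)hex-5-en-1-yl]-2,3-dihydro-4H-chromen-4-one
Conditions: 1-[3,5-bis(trifluoromethyl)phenyl]-3-(6'-methoxycinchonan-9-yl)thiourea (20 mol %; from 9-amino-9-deoxy-epi-quinidine or 9-amino-9-deoxy-epi-quinine, using the pseudoenantiomer that gives the (2S)-flavanone), toluene, 0 °C → rt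
Reagents that add atoms: none
Why: Bifunctional catalysis of an intramolecular 6-endo-trig oxa-Michael addition: the quinuclidine nitrogen activates the only free phenol (on C8a) while the thiourea binds the enone carbonyl, so the oxygen is delivered to one face of Cβ and C2 is set under catalyst control with little influence from the remote side-chain centre; the C5 acetal ether twists the ketone out of the ring plane and weakens the O–H···O=C bond that otherwise retards closure.

Step 17
Reactants: 29 (2S)-2-[2,4-bis(methoxymethoxy)phenyl]-5,7-bis(methoxymethoxy)-8-[(2R)-5-methyl-2-(prop-1-en-2-yl)hex-5-en-1-yl]-2,3-dihydro-4H-chromen-4-one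
Product: 30 remangiflavanone B, (2S)-2-(2,4-dihydroxyphenyl)-5,7-dihydroxy-8-[(2R)-5-methyl-2-(prop-1-en-2-yl)hex-5-en-1-yl]-2,3-dihydro-4H-chromen-4-one
Conditions: 3 M aq HCl, MeOH, 40 °C
Reagents that add atoms: none
Why: Acid-catalysed acetal exchange with methanol removes the four methoxymethyl ethers under conditions mild enough for the 1,1-disubstituted alkenes, and no base is present that could open the flavanone and scramble C2.

**Compound list**

1 | phloroglucinol | Oc1cc(O)cc(O)c1 | starting material
2 | 3,5-bis(methoxymethoxy)phenol | COCOc1cc(O)cc(OCOC)c1 | intermediate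
3 | 3,5-bis(methoxymethoxy)phenyl N,N-diethylcarbamate | CCN(CC)C(=O)Oc1cc(OCOC)cc(OCOC)c1 | intermediate
4 | 2-lithio-3,5-bis(methoxymethoxy)phenyl N,N-diethylcarbamate (not isolated) | CCN(CC)C(=O)Oc1cc(OCOC)cc(OCOC)c1[Li] | intermediate
5 | 3,5-bis(methoxymethoxy)-2-(trimethylsilyl)phenyl N,N-diethylcarbamate | CCN(CC)C(=O)Oc1cc(OCOC)cc(OCOC)c1[Si](C)(C)C | intermediate
6 | 2-lithio-3,5-bis(methoxymethoxy)-6-(trimethylsilyl)phenyl N,N-diethylcarbamate (not isolated) | CCN(CC)C(=O)Oc1c([Li])c(OCOC)cc(OCOC)c1[Si](C)(C)C | intermediate
7 | 2-iodo-3,5-bis(methoxymethoxy)-6-(trimethylsilyl)phenyl N,N-diethylcarbamate | CCN(CC)C(=O)Oc1c(I)c(OCOC)cc(OCOC)c1[Si](C)(C)C | intermediate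
8 | 2-iodo-3,5-bis(methoxymethoxy)-6-(trimethylsilyl)phenol | Oc1c(I)c(OCOC)cc(OCOC)c1[Si](C)(C)C | intermediate
9 | 2-iodo-3,5-bis(methoxymethoxy)-6-(trimethylsilyl)phenyl trifluoromethanesulfonate | O=S(=O)(Oc1c(I)c(OCOC)cc(OCOC)c1[Si](C)(C)C)C(F)(F)F | intermediate
10 | 3-methylbut-2-enoic acid | CC(C)=CC(=O)O | starting material
11 | (4S)-4-benzyl-1,3-oxazolidin-2-one | O=C1N[C@@H](Cc2ccccc2)CO1 | starting material
12 | 3-methylbut-2-enoic pivalic anhydride (not isolated) | CC(C)=CC(=O)OC(=O)C(C)(C)C | intermediate
13 | (4S)-4-benzyl-3-(3-methylbut-2-enoyl)-1,3-oxazolidin-2-one | CC(C)=CC(=O)N1[C@@H](Cc2ccccc2)COC1=O | intermediate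
14 | 3-methylbut-3-en-1-ol | C=C(C)CCO | starting material
15 | 3-methylbut-3-en-1-yl trifluoromethanesulfonate | C=C(C)CCOS(=O)(=O)C(F)(F)F | intermediate
16 | sodium (Z)-dienolate of 13 (not isolated) | C=C(C)/C=C(\[O-])N1[C@@H](Cc2ccccc2)COC1=O.[Na+] | intermediate
17 | (4S)-4-benzyl-3-[(2S)-5-methyl-2-(prop-1-en-2-yl)hex-5-enoyl]-1,3-oxazolidin-2-one | C=C(C)CC[C@H](C(=O)N1[C@@H](Cc2ccccc2)COC1=O)C(=C)C | intermediate
18 | (2S)-5-methyl-2-(prop-1-en-2-yl)hex-5-en-1-ol | C=C(C)CC[C@H](CO)C(=C)C | intermediate
19 | (2S)-1-iodo-5-methyl-2-(prop-1-en-2-yl)hex-5-ene | C=C(C)CC[C@H](CI)C(=C)C | intermediate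
20 | [(2S)-5-methyl-2-(prop-1-en-2-yl)hex-5-en-1-yl]zinc iodide (not isolated) | C=C(C)CC[C@H](C[Zn]I)C(=C)C | intermediate
21 | 3,5-bis(methoxymethoxy)-2-[(2R)-5-methyl-2-(prop-1-en-2-yl)hex-5-en-1-yl]-6-(trimethylsilyl)phenyl trifluoromethanesulfonate | C=C(C)CC[C@H](Cc1c(OCOC)cc(OCOC)c([Si](C)(C)C)c1OS(=O)(=O)C(F)(F)F)C(=C)C | intermediate
22 | 2,4-dihydroxybenzaldehyde | O=Cc1ccc(O)cc1O | starting material
23 | 2,4-bis(methoxymethoxy)benzaldehyde | COCOc1ccc(C=O)c(OCOC)c1 | intermediate
24 | malonic acid | OC(=O)CC(=O)O | starting material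
25 | 2-[2,4-bis(methoxymethoxy)benzylidene]malonic acid (not isolated) | OC(=O)C(=Cc1ccc(OCOC)cc1OCOC)C(=O)O | intermediate
26 | (2E)-3-[2,4-bis(methoxymethoxy)phenyl]prop-2-enoic acid | OC(=O)/C=C/c1ccc(OCOC)cc1OCOC | intermediate
27 | 4,6-bis(methoxymethoxy)-3-[(2R)-5-methyl-2-(prop-1-en-2-yl)hex-5-en-1-yl]benzyne, triple bond between the former C–Si and C–OTf carbons (not isolated) | C=C(C)CC[C@H](CC1=C(OCOC)C=C(OCOC)C#C1)C(=C)C | intermediate
28 | (2E)-3-[2,4-bis(methoxymethoxy)phenyl]-1-{2-hydroxy-4,6-bis(methoxymethoxy)-3-[(2R)-5-methyl-2-(prop-1-en-2-yl)hex-5-en-1-yl]phenyl}prop-2-en-1-one | C=C(C)CC[C@H](Cc1c(OCOC)cc(OCOC)c(C(=O)/C=C/c2ccc(OCOC)cc2OCOC)c1O)C(=C)C | intermediate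
29 | (2S)-2-[2,4-bis(methoxymethoxy)phenyl]-5,7-bis(methoxymethoxy)-8-[(2R)-5-methyl-2-(prop-1-en-2-yl)hex-5-en-1-yl]-2,3-dihydro-4H-chromen-4-one | C=C(C)CC[C@H](Cc1c(OCOC)cc(OCOC)c2c1O[C@H](c1ccc(OCOC)cc1OCOC)CC2=O)C(=C)C | intermediate
30 | remangiflavanone B, (2S)-2-(2,4-dihydroxyphenyl)-5,7-dihydroxy-8-[(2R)-5-methyl-2-(prop-1-en-2-yl)hex-5-en-1-yl]-2,3-dihydro-4H-chromen-4-one | C=C(C)CC[C@H](Cc1c(O)cc(O)c2c1O[C@H](c1ccc(O)cc1O)CC2=O)C(=C)C | target

**Step count**

Total step count: 17. Longest linear sequence: 10 steps (steps 1–6, 12, 15, 16, 17).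

**Steps most likely to fail**

Step 15. What may go wrong: the aryl carbanion is protonated before it reaches the ester carbonyl (plain O-arylation), the unsaturated acid and the product are lost by conjugate addition, or the product phenoxide closes in the hot basic medium to the flavanone without control at C2. The fallback sets out from 21 and keeps the enone out of the aryne step. The aryne from 21 is generated with CsF in THF in the presence of acetic acid, a saturated acid that cannot undergo conjugate addition and whose insertion product cannot cyclise. This should give 1-{2-hydroxy-4,6-bis(methoxymethoxy)-3-[(2R)-5-methyl-2-(prop-1-en-2-yl)hex-5-en-1-yl]phenyl}ethan-1-one F1 by the same C–O insertion. F1 is then condensed with aldehyde 23 (KOH, EtOH, rt, Claisen–Schmidt condensation), which comes back to the route at chalcone 28.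

Step 16. What may go wrong: closure onto the electron-rich, hydrogen-bonded enone is slow and reversible, and facial selection is poor, so C2 is formed as a mixture. The fallback sets out from 28 and gives up catalyst control. Thermodynamic cyclisation (NaOAc, EtOH, reflux) should give 29 together with its C2 epimer, the (2R)-flavanone F2. Because the side-chain centre is fixed, the two are diastereomers and are separated by preparative HPLC. F2 is put back under the same conditions, where ring opening and reclosure through the chalcone re-equilibrate it. The route is rejoined at 29.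

Step 9. What may go wrong: the homoallylic triflate eliminates or ionises with participation of its alkene, or the dienolate is alkylated at oxygen or at the γ-carbon instead of Cα. The fallback sets out from 10 and replaces asymmetric induction by separation of diastereomers. Acid 10 is converted with LiN(i-Pr)2 (2.2 equiv, THF, 0 °C) into dilithium 3-methylbuta-1,3-diene-1,1-diolate F3. This far more nucleophilic dianion is alkylated at Cα by commercial 4-bromo-2-methylbut-1-ene to give racemic 5-methyl-2-(prop-1-en-2-yl)hex-5-enoic acid F4. Activation with t-BuCOCl/Et3N gives the mixed pivalic anhydride F5, and acylation of 11 (LiCl, rt) should give imide 17 together with its (2R)-epimer, (4S)-4-benzyl-3-[(2R)-5-methyl-2-(prop-1-en-2-yl)hex-5-enoyl]-1,3-oxazolidin-2-one F6. The two are separated by chromatography and the route is rejoined at 17.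

**Further compounds**

F1 | step 15 | 1-{2-hydroxy-4,6-bis(methoxymethoxy)-3-[(2R)-5-methyl-2-(prop-1-en-2-yl)hex-5-en-1-yl]phenyl}ethan-1-one | C=C(C)CC[C@H](Cc1c(OCOC)cc(OCOC)c(C(C)=O)c1O)C(=C)C
F2 | step 16 | (2R)-2-[2,4-bis(methoxymethoxy)phenyl]-5,7-bis(methoxymethoxy)-8-[(2R)-5-methyl-2-(prop-1-en-2-yl)hex-5-en-1-yl]-2,3-dihydro-4H-chromen-4-one | C=C(C)CC[C@H](Cc1c(OCOC)cc(OCOC)c2c1O[C@@H](c1ccc(OCOC)cc1OCOC)CC2=O)C(=C)C
F3 | step 9 | dilithium 3-methylbuta-1,3-diene-1,1-diolate | [Li+].[Li+].[O-]C([O-])=CC(C)=C
F4 | step 9 | rac-5-methyl-2-(prop-1-en-2-yl)hex-5-enoic acid | C=C(C)CCC(C(=O)O)C(=C)C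
F5 | step 9 | rac-5-methyl-2-(prop-1-en-2-yl)hex-5-enoic pivalic anhydride | C=C(C)CCC(C(=O)OC(=O)C(C)(C)C)C(=C)C
F6 | step 9 | (4S)-4-benzyl-3-[(2R)-5-methyl-2-(prop-1-en-2-yl)hex-5-enoyl]-1,3-oxazolidin-2-one | C=C(C)CC[C@@H](C(=O)N1[C@@H](Cc2ccccc2)COC1=O)C(=C)C
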